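The ten-membered carbocycle is closed last, at C5–C6. C6 is the lactone carbinol and C5 a methylene two bonds from furanone carbon C3, so C5 becomes a primary alkylchromium (from the iodide, cobalt-catalysed) that adds to a C6 aldehyde. One operation closes the oxygen-bridged medium ring (C3–C10 with the furanone oxygen) and sets C6 under control of C7. The precursor is an open-chain furan-3(2H)-one: at C3 it carries the Roche-ester-derived CH(CH3)CH2I arm (C4 preset), at C10 an aldol-derived chain with the C6 aldehyde, C8 silyl ether and a C11 bromovinyl group, later carbonylated to the α-methylene lactone.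

Key step: step 19

Remark: carbons are numbered as in the germacrane skeleton of the target (C1 furanone carbonyl, C2=C3, C4 with methyl C15, C5, C6 lactone carbinol, C7, C8 ester carbinol, C9, C10 with methyl C14 and the ring oxygen, C11=C13, C12 lactone carbonyl); "as in the target" means the same spatial arrangement whatever the CIP letter, and both enantiomers of 3-bromo-2-hydroxy-2-methylpropanoic acid and of citramalic acid are taken as commercial.

Step 1
Reactants: 1 methyl (S)-3-hydroxy-2-methylpropanoate
Product: 2 methyl (S)-3-[(tert-butyldimethylsilyl)oxy]-2-methylpropanoate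
Conditions: TBSCl, imidazole, DMF, 0 °C to rt
Reagents that add atoms: tert-butyldimethylsilyl chloride, CC(C)(C)[Si](C)(C)Cl
Why: Standard silylation of the primary alcohol; the stereocentre is untouched.

Step 2
Reactants: 2 methyl (S)-3-[(tert-butyldimethylsilyl)oxy]-2-methylpropanoate
Product: 3 (S)-3-[(tert-butyldimethylsilyl)oxy]-2-methylpropanal
Conditions: i-Bu2AlH, CH2Cl2, −78 °C
Reagents that add atoms: none
Why: Low-temperature partial reduction of the ester by i-Bu2AlH through a stable tetrahedral aluminate gives the aldehyde without epimerisation.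

Step 3
Reactants: 3 (S)-3-[(tert-butyldimethylsilyl)oxy]-2-methylpropanal
Product: 4 (R)-tert-butyldimethyl[(2-methylbut-3-yn-1-yl)oxy]silane
Conditions: dimethyl (1-diazo-2-oxopropyl)phosphonate, K2CO3, MeOH, 0 °C to rt
Reagents that add atoms: dimethyl (1-diazo-2-oxopropyl)phosphonate, COP(=O)(OC)C(=[N+]=[N-])C(C)=O
Why: Ohira–Bestmann (Seyferth–Gilbert) homologation gives the terminal alkyne under mild carbonate conditions that keep the α-stereocentre, the future C4.

Step 4
Reactants: 5 3-bromobut-3-en-1-ol
Product: 6 3-bromobut-3-enoic acid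
Conditions: CrO3, H2SO4, H2O, acetone, 0 °C
Reagents that add atoms: water, O
Why: Jones oxidation of the primary alcohol through the aldehyde hydrate; the vinyl bromide is inert to chromic acid.

Step 5
Reactants: 6 3-bromobut-3-enoic acid; 7 (R)-4-benzyl-1,3-thiazolidine-2-thione
Product: 8 1-[(4R)-4-benzyl-2-thioxo-1,3-thiazolidin-3-yl]-3-bromobut-3-en-1-one
Conditions: EDC·HCl, DMAP (cat.), CH2Cl2, 0 °C
Reagents that add atoms: none
Why: Carbodiimide (Steglich-type) N-acylation of the thiazolidinethione at low temperature, which keeps the β,γ-unsaturation.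

Step 6
Reactants: 9 (S)-3-bromo-2-hydroxy-2-methylpropanoic acid
Product: 11 (R)-2,3-dihydroxy-2-methylpropanoic acid, via potassium glycidate 10 (not isolated)
Conditions: KOH, H2O, rt to 80 °C; HCl to pH 2
Reagents that add atoms: potassium hydroxide, [K+].[OH-]
Why: Intramolecular Williamson closure to the glycidate, then hydroxide opening at the CH2 terminus; no bond to the stereocentre is broken, so the (S)-bromohydrin gives the (R)-diol.

Step 7
Reactants: 11 (R)-2,3-dihydroxy-2-methylpropanoic acid
Product: 12 methyl (R)-2,2,4-trimethyl-1,3-dioxolane-4-carboxylate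
Conditions: 2,2-dimethoxypropane, MeOH, TsOH·H2O (cat.), 50 °C
Reagents that add atoms: 2,2-dimethoxypropane, COC(C)(C)OC; methanol, CO
Why: Fischer esterification and acetalisation in one operation, the 1,2-diol closing the five-membered isopropylidene acetal.

Step 8
Reactants: 12 methyl (R)-2,2,4-trimethyl-1,3-dioxolane-4-carboxylate
Product: 13 (R)-2,2,4-trimethyl-1,3-dioxolane-4-carboxylic acid
Conditions: LiOH·H2O, THF–H2O, 0 °C to rt; HCl to pH 3 at 0 °C
Reagents that add atoms: lithium hydroxide, [Li+].[OH-]
Why: Saponification of the methyl ester; the acetal and the quaternary stereocentre are stable to base.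

Step 9
Reactants: 14 (R)-citramalic acid
Product: 15 2-[(4R)-2,2,4-trimethyl-5-oxo-1,3-dioxolan-4-yl]acetic acid
Conditions: 2,2-dimethoxypropane, TsOH·H2O (cat.), CH2Cl2, rt
Reagents that add atoms: 2,2-dimethoxypropane, COC(C)(C)OC
Why: Seebach-type acetalisation of the α-hydroxy acid unit to the dioxolanone leaves the CH2CO2H arm free and keeps the quaternary centre, the future C10.

Step 10
Reactants: 15 2-[(4R)-2,2,4-trimethyl-5-oxo-1,3-dioxolan-4-yl]acetic acid
Product: 17 (R)-3-hydroxy-3-methyloxolan-2-one, via hydroxyethyl dioxolanone 16 (not isolated)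
Conditions: BH3·SMe2, THF, 0 °C to rt; MeOH; TsOH·H2O (cat.), CH2Cl2, rt
Reagents that add atoms: none
Why: Chemoselective borane reduction of the free acid, then acid-catalysed translactonisation of the hydroxy dioxolanone to the five-membered lactone with loss of acetone.

Step 11
Reactants: 17 (R)-3-hydroxy-3-methyloxolan-2-one; 4 (R)-tert-butyldimethyl[(2-methylbut-3-yn-1-yl)oxy]silane
Product: 18 (3R,7R)-8-[(tert-butyldimethylsilyl)oxy]-1,3-dihydroxy-3,7-dimethyloct-5-yn-4-one
Conditions: n-BuLi (for 4), LiN(SiMe3)2 (for 17), THF, −78 to −40 °C; AcOH quench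
Reagents that add atoms: none
Why: Addition of the lithium acetylide to the non-enolisable lactone carbonyl (C1) stops at the lactolate, which opens on work-up to the α′-hydroxy ynone; the tertiary hydroxyl travels as its lithium alkoxide and no stereocentre is touched.

Step 12
Reactants: 18 (3R,7R)-8-[(tert-butyldimethylsilyl)oxy]-1,3-dihydroxy-3,7-dimethyloct-5-yn-4-one
Product: 19 (2R)-5-[(2S)-1-[(tert-butyldimethylsilyl)oxy]propan-2-yl]-2-(2-hydroxyethyl)-2-methylfuran-3(2H)-one
Conditions: (Ph3P)AuNTf2 (5 mol %), CH2Cl2, rt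
Reagents that add atoms: none
Why: Gold-catalysed 5-endo-dig cycloisomerisation of the α′-hydroxy ynone: the C10 hydroxyl adds to the gold-activated alkyne at C3 and protodeauration gives the furan-3(2H)-one under neutral conditions that leave C4 untouched.

Step 13
Reactants: 19 (2R)-5-[(2S)-1-[(tert-butyldimethylsilyl)oxy]propan-2-yl]-2-(2-hydroxyethyl)-2-methylfuran-3(2H)-one
Product: 20 2-[(2R)-5-[(2S)-1-[(tert-butyldimethylsilyl)oxy]propan-2-yl]-2-methyl-3-oxo-2,3-dihydrofuran-2-yl]acetaldehyde
Conditions: Dess–Martin periodinane, CH2Cl2, 0 °C to rt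
Reagents that add atoms: none
Why: Dess–Martin oxidation of the primary alcohol to the C8 aldehyde under non-basic conditions that avoid retro-oxa-Michael opening of the furanone.

Step 14
Reactants: 20 2-[(2R)-5-[(2S)-1-[(tert-butyldimethylsilyl)oxy]propan-2-yl]-2-methyl-3-oxo-2,3-dihydrofuran-2-yl]acetaldehyde; 8 1-[(4R)-4-benzyl-2-thioxo-1,3-thiazolidin-3-yl]-3-bromobut-3-en-1-one
Product: 21 syn-aldol adduct, 1-[(4R)-4-benzyl-2-thioxo-1,3-thiazolidin-3-yl]-(2R,3S)-2-(1-bromoethenyl)-3-hydroxy-4-[furanon-2-yl of 20]butan-1-one (C7 and C8 as in the target)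
Conditions: TiCl4, i-Pr2NEt, N-methyl-2-pyrrolidinone, CH2Cl2, −78 to 0 °C
Reagents that add atoms: none
Why: Crimmins titanium aldol: the chlorotitanium (Z)-enolate reacts at its α-carbon through the open "Evans-syn" chair on the face away from the auxiliary benzyl group, setting C7 and C8 syn with the configuration of the target.

Step 15
Reactants: 21 syn-aldol adduct
Product: 22 C8 tert-butyldimethylsilyl ether of 21
Conditions: TBSOTf, 2,6-lutidine, CH2Cl2, −78 to 0 °C
Reagents that add atoms: tert-butyldimethylsilyl triflate, CC(C)(C)[Si](C)(C)OS(=O)(=O)C(F)(F)F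
Why: Silylation of the hindered C8 hydroxyl with the silyl triflate masks it against β-elimination and against ketalisation onto the furanone once C6 is an aldehyde.

Step 16
Reactants: 22 C8 tert-butyldimethylsilyl ether of 21
Product: 23 C5 primary alcohol (22 without the primary silyl group)
Conditions: HF·pyridine, pyridine, THF, 0 °C
Reagents that add atoms: none
Why: Selective cleavage of the primary silyl ether in the presence of the hindered secondary one, by the usual rate difference in fluoride desilylation.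

Step 17
Reactants: 23 C5 primary alcohol
Product: 24 C5 primary iodide
Conditions: I2, PPh3, imidazole, CH2Cl2, 0 °C
Reagents that add atoms: iodine, [I][I]
Why: Appel-type iodination (Garegg–Samuelsson conditions) by SN2 displacement of the alkoxyphosphonium at C5; C4 is not involved.

Step 18
Reactants: 24 C5 primary iodide
Product: 25 iodo aldehyde, (2R,3S)-2-(1-bromoethenyl)-3-[(tert-butyldimethylsilyl)oxy]-4-[(2R)-5-(1-iodopropan-2-yl)-2-methyl-3-oxo-2,3-dihydrofuran-2-yl]butanal (C4 as in the target)
Conditions: i-Bu2AlH (1.2 equiv), CH2Cl2, −78 °C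
Reagents that add atoms: none
Why: Reductive cleavage of the N-acylthiazolidinethione by i-Bu2AlH stops at the aldehyde through a stable aluminium hemiaminal, the activated thioimide reacting before the vinylogous-ester carbonyl of the furanone.

Step 19
Reactants: 25 iodo aldehyde
Product: 26 (4S,6R,7S,8S,10R)-7-(1-bromoethenyl)-8-[(tert-butyldimethylsilyl)oxy]-6-hydroxy-4,10-dimethyl-3,10-epoxycyclodec-2-en-1-one (ring locants = target numbering)
Conditions: CrCl2 (8 equiv), cobalt phthalocyanine (CoPc, C32H16CoN8; 0.2 equiv), DMF–THF, rt, slow addition of 25 to 0.003 M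
Reagents that add atoms: none
Why: CrCl2 reduces the cobalt phthalocyanine to monovalent cobalt, which displaces iodide at C5; homolysis of the alkylcobalt gives the C5 radical, which divalent chromium captures as a trivalent alkylchromium that adds to the chromium-bound C6 aldehyde. The closest known reactions are the Takai–Utimoto cobalt-catalysed alkylchromium addition to aldehydes and Nozaki–Hiyama–Kishi closures of nine- and ten-membered rings with alkenyl and allyl halides. The new bond closes the oxygen-bridged ring as a 9-exo-trig addition counted through the furanone oxygen, which is at the same time the ten-membered carbocycle C1–C10. C6 is set by C7: Felkin–Anh attack anti to the C8(OTBS) branch places the new hydroxyl syn to the bromovinyl group and gives the 6R carbinol needed for the trans-fused lactone. The step needs chemoselection of the sp3 C–I bond over the vinyl C–Br bond and of the aldehyde over the furanone ketone; nickel-free cobalt/chromium conditions and the aldehyde selectivity of organochromium reagents secure both, and high dilution suppresses oligomerisation.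

Step 20
Reactants: 26 macrocyclic bromovinyl alcohol
Product: 27 C8 tert-butyldimethylsilyl ether of the desacyl target (6,12-lactone with the C11=C13 methylene)
Conditions: CO (1 atm), Pd(PPh3)4 (10 mol %), K2CO3, MeCN, 60 °C
Reagents that add atoms: carbon monoxide, [C-]#[O+]
Why: Palladium-catalysed carbonylative lactonisation (Stille–Cowell type): zerovalent palladium inserts into the vinyl C–Br bond, CO inserts, and the C6 hydroxyl captures the acylpalladium to close the α-methylene-γ-lactone; the trans fusion follows from C6 and C7.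

Step 21
Reactants: 27 C8 silyl ether of the desacyl target
Product: 28 desacyl target (C8 alcohol)
Conditions: HF·pyridine, THF, 0 °C to rt
Reagents that add atoms: none
Why: Fluoride cleavage of the C8 silyl ether under mildly acidic conditions that tolerate the α-methylene lactone and the furanone.

Step 22
Reactants: 28 desacyl target; 13 (R)-2,2,4-trimethyl-1,3-dioxolane-4-carboxylic acid
Product: 29 target as its 2′,3′-O-isopropylidene acetal
Conditions: 2,4,6-trichlorobenzoyl chloride, Et3N, DMAP, toluene, rt
Reagents that add atoms: none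
Why: Yamaguchi esterification: the mixed anhydride of the α-quaternary acid acylates the hindered C8 hydroxyl under DMAP catalysis without touching a stereocentre.

Step 23
Reactants: 29 target isopropylidene acetal
Product: 30 CNP0263764.2
Conditions: TFA–H2O (4:1), CH2Cl2, 0 °C
Reagents that add atoms: none
Why: Acid-catalysed hydrolysis of the isopropylidene acetal frees the 2,3-diol; lactone, furanone and ester survive brief aqueous acid.

Compound list
1 | methyl (S)-3-hydroxy-2-methylpropanoate | OC[C@H](C)C(=O)OC | starting material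
2 | methyl (S)-3-[(tert-butyldimethylsilyl)oxy]-2-methylpropanoate | CC(C)(C)[Si](C)(C)OC[C@H](C)C(=O)OC | intermediate
3 | (S)-3-[(tert-butyldimethylsilyl)oxy]-2-methylpropanal | CC(C)(C)[Si](C)(C)OC[C@H](C)C=O | intermediate
4 | (R)-tert-butyldimethyl[(2-methylbut-3-yn-1-yl)oxy]silane | CC(C)(C)[Si](C)(C)OC[C@H](C)C#C | intermediate
5 | 3-bromobut-3-en-1-ol | C=C(Br)CCO | starting material
6 | 3-bromobut-3-enoic acid | C=C(Br)CC(=O)O | intermediate
7 | (R)-4-benzyl-1,3-thiazolidine-2-thione | S=C1N[C@H](Cc2ccccc2)CS1 | starting material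
8 | 1-[(4R)-4-benzyl-2-thioxo-1,3-thiazolidin-3-yl]-3-bromobut-3-en-1-one | C=C(Br)CC(=O)N1[C@H](Cc2ccccc2)CSC1=S | intermediate
9 | (S)-3-bromo-2-hydroxy-2-methylpropanoic acid | OC(=O)[C@](C)(O)CBr | starting material
10 | potassium (R)-2-methyloxirane-2-carboxylate | [K+].[O-]C(=O)[C@@]1(C)CO1 | intermediate
11 | (R)-2,3-dihydroxy-2-methylpropanoic acid | OC(=O)[C@](C)(O)CO | intermediate
12 | methyl (R)-2,2,4-trimethyl-1,3-dioxolane-4-carboxylate | COC(=O)[C@](C)(OC1(C)C)CO1 | intermediate
13 | (R)-2,2,4-trimethyl-1,3-dioxolane-4-carboxylic acid | OC(=O)[C@](C)(OC1(C)C)CO1 | intermediate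
14 | (R)-citramalic acid, (R)-2-hydroxy-2-methylbutanedioic acid | OC(=O)[C@@](C)(CC(=O)O)O | starting material
15 | 2-[(4R)-2,2,4-trimethyl-5-oxo-1,3-dioxolan-4-yl]acetic acid | OC(=O)C[C@@]1(C)OC(C)(C)OC1=O | intermediate
16 | (5R)-5-(2-hydroxyethyl)-2,2,5-trimethyl-1,3-dioxolan-4-one | OCC[C@@]1(C)OC(C)(C)OC1=O | intermediate
17 | (R)-3-hydroxy-3-methyloxolan-2-one | C[C@@]1(O)CCOC1=O | intermediate
18 | (3R,7R)-8-[(tert-butyldimethylsilyl)oxy]-1,3-dihydroxy-3,7-dimethyloct-5-yn-4-one | CC(C)(C)[Si](C)(C)OC[C@H](C)C#CC(=O)[C@@](C)(CCO)O | intermediate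
19 | (2R)-5-[(2S)-1-[(tert-butyldimethylsilyl)oxy]propan-2-yl]-2-(2-hydroxyethyl)-2-methylfuran-3(2H)-one | CC(C)(C)[Si](C)(C)OC[C@H](C)C1=CC(=O)[C@@](C)(CCO)O1 | intermediate
20 | 2-[(2R)-5-[(2S)-1-[(tert-butyldimethylsilyl)oxy]propan-2-yl]-2-methyl-3-oxo-2,3-dihydrofuran-2-yl]acetaldehyde | CC(C)(C)[Si](C)(C)OC[C@H](C)C1=CC(=O)[C@@](C)(CC=O)O1 | intermediate
21 | syn-aldol adduct, (2R,3S)-2-(1-bromoethenyl)-3-hydroxybutanoyl thiazolidinethione carrying the furanone of 20 at C4 of the chain | CC(C)(C)[Si](C)(C)OC[C@H](C)C1=CC(=O)[C@@](C)(C[C@H](O)[C@@H](C(Br)=C)C(=O)N2[C@H](Cc3ccccc3)CSC2=S)O1 | intermediate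
22 | C8 tert-butyldimethylsilyl ether of 21 | CC(C)(C)[Si](C)(C)OC[C@H](C)C1=CC(=O)[C@@](C)(C[C@H](O[Si](C)(C)C(C)(C)C)[C@@H](C(Br)=C)C(=O)N2[C@H](Cc3ccccc3)CSC2=S)O1 | intermediate
23 | C5 primary alcohol from 22 | OC[C@H](C)C1=CC(=O)[C@@](C)(C[C@H](O[Si](C)(C)C(C)(C)C)[C@@H](C(Br)=C)C(=O)N2[C@H](Cc3ccccc3)CSC2=S)O1 | intermediate
24 | C5 primary iodide from 23 | IC[C@H](C)C1=CC(=O)[C@@](C)(C[C@H](O[Si](C)(C)C(C)(C)C)[C@@H](C(Br)=C)C(=O)N2[C@H](Cc3ccccc3)CSC2=S)O1 | intermediate
25 | iodo aldehyde, (2R,3S)-2-(1-bromoethenyl)-3-[(tert-butyldimethylsilyl)oxy]-4-[(2R)-5-(1-iodopropan-2-yl)-2-methyl-3-oxo-2,3-dihydrofuran-2-yl]butanal | IC[C@H](C)C1=CC(=O)[C@@](C)(C[C@H](O[Si](C)(C)C(C)(C)C)[C@@H](C(Br)=C)C=O)O1 | intermediate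
26 | (4S,6R,7S,8S,10R)-7-(1-bromoethenyl)-8-[(tert-butyldimethylsilyl)oxy]-6-hydroxy-4,10-dimethyl-3,10-epoxycyclodec-2-en-1-one | O[C@@H]1C[C@H](C)C2=CC(=O)[C@@](C)(C[C@H](O[Si](C)(C)C(C)(C)C)[C@H]1C(Br)=C)O2 | intermediate
27 | C8 tert-butyldimethylsilyl ether of the desacyl target | C=C1C(=O)O[C@@H]2C[C@H](C)C3=CC(=O)[C@@](C)(C[C@H](O[Si](C)(C)C(C)(C)C)[C@@H]12)O3 | intermediate
28 | desacyl target, the C8 alcohol | C=C1C(=O)O[C@@H]2C[C@H](C)C3=CC(=O)[C@@](C)(C[C@H](O)[C@@H]12)O3 | intermediate
29 | target as its 2′,3′-O-isopropylidene acetal | C=C1C(=O)O[C@@H]2C[C@H](C)C3=CC(=O)[C@@](C)(C[C@H](OC(=O)[C@](C)(OC4(C)C)CO4)[C@@H]12)O3 | intermediate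
30 | CNP0263764.2, the C8 (2R)-2,3-dihydroxy-2-methylpropanoate of the (4S,6R,7S,8S,10R) furanone lactone | C=C1C(=O)O[C@@H]2C[C@H](C)C3=CC(=O)[C@@](C)(C[C@H](OC(=O)[C@](C)(O)CO)[C@@H]12)O3 | target

Total step count: 23. Longest linear sequence: 16 steps (steps 1–3, then 11–23, from 1).

Steps most likely to fail

1. Step 19. The C5 organometallic may be lost before it reaches the aldehyde (protonation, β-hydride loss from the alkylcobalt to the isopropenyl furanone, intermolecular coupling), and the facial bias at C6 may be weak. The fallback reverses the polarity of the closing bond. It sets out from lactone 17: commercial 2-methylbut-1-en-3-yne replaces 4, and the operations of steps 11–15 and 18 give in turn the ynone diol F1, the 5-isopropenylfuranone alcohol F2, its aldehyde F3, the aldol adduct F4, the silyl ether F5 and the aldehyde F6. SmI2 (HMPA, t-BuOH, THF, −78 °C, high dilution) would then reduce the C6 aldehyde to a ketyl that adds to C5, the terminus of the cross-conjugated dienone. Protonation of the samarium dienolate creates C4, and DBU equilibration should favour the 4S epimer, which keeps H4 in the furanone plane next to C2–H. That compound is 26, where the route is rejoined.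

2. Step 22. Acylation of the hindered C8 hydroxyl by an α-quaternary mixed anhydride may be slower than base-induced migration of the lactone from O6 to O8 or conjugate addition of DMAP to the methylene lactone. The fallback uses a smaller acyl donor and a different unmasking. It sets out from 28: the potassium glycidate 10 (isolated by stopping step 6 at room temperature) is coupled under the same Yamaguchi activation to give the epoxy ester F7. Dilute HClO4 in THF–H2O should then open the epoxide at its CH2 terminus, with C2′ untouched, and give the target 30 directly.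

3. Step 20. The acylpalladium may be captured too slowly by the ring-bound C6 hydroxyl, so that reduction of the vinyl bromide or oligomerisation takes over. The fallback separates carbonylation from ring closure. It sets out from 26: methoxycarbonylation (CO, Pd(OAc)2, PPh3, Et3N, MeOH–DMF, 60 °C) gives the hydroxy acrylate F8, which should lactonise with TsOH in toluene to 27.

Further compounds
F1 | step 19 | (3R)-1,3-dihydroxy-3,7-dimethyloct-7-en-5-yn-4-one | C=C(C)C#CC(=O)[C@@](C)(CCO)O
F2 | step 19 | (2R)-2-(2-hydroxyethyl)-2-methyl-5-(prop-1-en-2-yl)furan-3(2H)-one | C=C(C)C1=CC(=O)[C@@](C)(CCO)O1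
F3 | step 19 | 2-[(2R)-2-methyl-3-oxo-5-(prop-1-en-2-yl)-2,3-dihydrofuran-2-yl]acetaldehyde | C=C(C)C1=CC(=O)[C@@](C)(CC=O)O1
F4 | step 19 | isopropenyl analogue of aldol adduct 21 | C=C(C)C1=CC(=O)[C@@](C)(C[C@H](O)[C@@H](C(Br)=C)C(=O)N2[C@H](Cc3ccccc3)CSC2=S)O1
F5 | step 19 | C8 tert-butyldimethylsilyl ether of F4 | C=C(C)C1=CC(=O)[C@@](C)(C[C@H](O[Si](C)(C)C(C)(C)C)[C@@H](C(Br)=C)C(=O)N2[C@H](Cc3ccccc3)CSC2=S)O1
F6 | step 19 | (2R,3S)-2-(1-bromoethenyl)-3-[(tert-butyldimethylsilyl)oxy]-4-[(2R)-2-methyl-3-oxo-5-(prop-1-en-2-yl)-2,3-dihydrofuran-2-yl]butanal | C=C(C)C1=CC(=O)[C@@](C)(C[C@H](O[Si](C)(C)C(C)(C)C)[C@@H](C(Br)=C)C=O)O1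
F7 | step 22 | C8 (2R)-2-methyloxirane-2-carboxylate of 28 | C=C1C(=O)O[C@@H]2C[C@H](C)C3=CC(=O)[C@@](C)(C[C@H](OC(=O)[C@](C)(O4)C4)[C@@H]12)O3
F8 | step 20 | methyl 2-substituted acrylate from 26 (CO2Me in place of Br) | O[C@@H]1C[C@H](C)C2=CC(=O)[C@@](C)(C[C@H](O[Si](C)(C)C(C)(C)C)[C@H]1C(=C)C(=O)OC)O2
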